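The synthesis rests on removing ring C from the luteolin half. The three-carbon bridge C4–C3–C2 ties C4a to O1 on flavone ring A. It is read as one CO molecule plus the two sp carbons of a protected catechol acetylene. One palladium-catalysed carbonylative alkynylation–annulation makes C4a–C4, C4–C3 and O1–C2 and closes the pyranone. Its precursor is the finished tetra-ortho-substituted biaryl. This is a phloroglucinol ring with iodine at the future C4a, its only free hydroxyl at the future C8a, and catechol ring B at the future C8. The ring B aldehyde is masked as a dioxolane. The base-sensitive (2S)-flavanone is built from that aldehyde afterwards, and eight benzyl ethers are removed last.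

Key step: step 9

Assumption: the given structure defines only C2 of the flavanone (S). The hindered C2'–C8'' biaryl axis has no descriptor, so it is carried as a racemic element. The goal is taken to be the (2S) compound whatever its axial configuration. If the axis epimers do not interconvert, they can be separated at the protected or the free stage.

Step 1
Reactants: 1 2-bromo-3-hydroxy-4-methoxybenzaldehyde
Product: 2 2-bromo-3,4-dihydroxybenzaldehyde
Conditions: BBr3 (2.5 equiv), CH2Cl2, −78 °C to rt; then H2O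
Reagents that add atoms: none
Why: Lewis-acid cleavage of the aryl methyl ether (BBr3 demethylation) frees the catechol while the molecule holds only an aryl bromide and an aldehyde, so both ring B oxygens can then carry hydrogenolysable groups.

Step 2
Reactants: 2 2-bromo-3,4-dihydroxybenzaldehyde
Product: 3 3,4-bis(benzyloxy)-2-bromobenzaldehyde
Conditions: BnBr (2.3 equiv), K2CO3 (3 equiv), DMF, 60 °C
Reagents that add atoms: benzyl bromide, BrCc1ccccc1
Why: Williamson etherification of both phenoxides proceeds cleanly because the aldehyde cannot enolise and the aryl bromide is inert to carbonate.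

Step 3
Reactants: 3 3,4-bis(benzyloxy)-2-bromobenzaldehyde
Product: 4 2-[3,4-bis(benzyloxy)-2-bromophenyl]-1,3-dioxolane
Conditions: HOCH2CH2OH (5 equiv), p-TsOH·H2O (cat.), toluene, reflux, Dean–Stark
Reagents that add atoms: ethylene glycol, OCCO
Why: Acid-catalysed acetalisation with azeotropic water removal shields the aldehyde from the organolithium step and, later, from lactol formation with the free phenol across the biaryl axis.

Step 4
Reactants: 4 2-[3,4-bis(benzyloxy)-2-bromophenyl]-1,3-dioxolane
Product: 6 2-[2,3-bis(benzyloxy)-6-(1,3-dioxolan-2-yl)phenyl]-4,4,5,5-tetramethyl-1,3,2-dioxaborolane, via aryllithium 5 (not isolated)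
Conditions: n-BuLi (1.05 equiv), THF, −78 °C, 15 min; iPrOBpin (1.3 equiv), −78 °C to rt; aq. NH4Cl
Reagents that add atoms: 2-isopropoxy-4,4,5,5-tetramethyl-1,3,2-dioxaborolane, CC(C)OB1OC(C)(C)C(C)(C)O1
Why: Bromine–lithium exchange at −78 °C is far faster than deprotonation of the benzylic ether CH2 groups, the aryllithium is held by the flanking acetal and ether oxygens, and borate trapping gives the pinacol boronate.

Step 5
Reactants: 7 3,5-bis(benzyloxy)phenol
Product: 8 3,5-bis(benzyloxy)-2-iodophenol
Conditions: NIS (1.0 equiv), CH2Cl2, −20 to 0 °C, dark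
Reagents that add atoms: N-iodosuccinimide, O=C1CCC(=O)N1I
Why: Electrophilic aromatic iodination of the phloroglucinol ring should take the carbon between the small, NIS-hydrogen-bonding hydroxyl and one benzyloxy group rather than the carbon crowded by two benzyloxy groups, and it avoids alkyllithium bases that would attack benzyl ethers.

Step 6
Reactants: 8 3,5-bis(benzyloxy)-2-iodophenol; 6 2-[2,3-bis(benzyloxy)-6-(1,3-dioxolan-2-yl)phenyl]-4,4,5,5-tetramethyl-1,3,2-dioxaborolane
Product: 9 2-[2,3-bis(benzyloxy)-6-(1,3-dioxolan-2-yl)phenyl]-3,5-bis(benzyloxy)phenol (racemic axis)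
Conditions: Pd(OAc)2 (5 mol %), SPhos (10 mol %), K3PO4 (4 equiv), 6 (1.5 equiv), toluene/H2O 10:1, 100 °C
Reagents that add atoms: none
Why: Suzuki–Miyaura coupling with a bulky electron-rich biarylphosphine is established for tetra-ortho-substituted biaryls, placing boron on ring B avoids the rapid protodeboronation of 2,4,6-trioxygenated arylborons, and the acetal and the phenoxide both tolerate aqueous phosphate.

Step 7
Reactants: 9 2-[2,3-bis(benzyloxy)-6-(1,3-dioxolan-2-yl)phenyl]-3,5-bis(benzyloxy)phenol
Product: 10 2-[2,3-bis(benzyloxy)-6-(1,3-dioxolan-2-yl)phenyl]-3,5-bis(benzyloxy)-6-iodophenol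
Conditions: NIS (1.0 equiv), solid NaHCO3, CH2Cl2, −20 to 0 °C, dark; chromatography on Et3N-washed silica
Reagents that add atoms: N-iodosuccinimide, O=C1CCC(=O)N1I
Why: Electrophilic aromatic iodination goes to the trioxygenated ring only and should prefer C6 next to the hydroxyl, because C4 lies between two benzyloxy groups of which one is pushed towards it by ring B, while the buffer keeps the phenol from exchanging into the acetal.

Step 8
Reactants: 11 3,4-bis(benzyloxy)benzaldehyde
Product: 12 1,2-bis(benzyloxy)-4-ethynylbenzene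
Conditions: dimethyl (1-diazo-2-oxopropyl)phosphonate (1.3 equiv), K2CO3 (2 equiv), MeOH/THF, rt
Reagents that add atoms: dimethyl (1-diazo-2-oxopropyl)phosphonate, COP(=O)(OC)C(=[N+]=[N-])C(C)=O
Why: Ohira–Bestmann homologation (Seyferth–Gilbert type) turns a non-enolisable aryl aldehyde into the terminal alkyne in one mild basic step that leaves benzyl ethers untouched.

Step 9
Reactants: 10 2-[2,3-bis(benzyloxy)-6-(1,3-dioxolan-2-yl)phenyl]-3,5-bis(benzyloxy)-6-iodophenol; 12 1,2-bis(benzyloxy)-4-ethynylbenzene
Product: 15 5,7-bis(benzyloxy)-8-[2,3-bis(benzyloxy)-6-(1,3-dioxolan-2-yl)phenyl]-2-[3,4-bis(benzyloxy)phenyl]-4H-chromen-4-one, via hydroxyaryl ynone 13 (not isolated), via diethylamino enone 14 (not isolated)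
Conditions: PdCl2(PPh3)2 (5 mol %), CO (10 bar), 12 (1.5 equiv), Et2NH/DMF 1:1, 90 °C, no copper salt
Reagents that add atoms: carbon monoxide, [C-]#[O+]
Why: PdCl2(PPh3)2 is reduced in situ to zerovalent palladium, which inserts into the carbon–iodine bond of 10; migratory insertion of CO gives an aroylpalladium iodide that takes up the amine-deprotonated alkyne 12 and reductively eliminates ynone 13. Conjugate addition of Et2NH converts 13 into push–pull enone 14, and the adjacent phenol then attacks its β-carbon and expels the amine. The closest known reaction type is the palladium-catalysed carbonylative annulation of 2-iodophenols with terminal arylacetylenes in a secondary amine, that is a carbonylative Sonogashira coupling followed by cyclisation. Ring C closes in the 6-endo mode (addition–elimination at the β-carbon of 14), whereas direct attack of phenoxide on 13 could also go 5-exo-dig to an aurone, a path that prior amine addition shuts off. No stereocentre is formed, and site selectivity is built into 10, because the halogen occupies the carbon that becomes C4a and the one unprotected oxygen, wedged between that carbon and the ring B-bearing carbon, must become O1, which places ring B at C8. Acyl transfer is favoured over direct alkynyl transfer by CO pressure and the absence of copper, and the benzyl ethers and the dioxolane are inert to amine, CO and palladium.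

Step 10
Reactants: 15 5,7-bis(benzyloxy)-8-[2,3-bis(benzyloxy)-6-(1,3-dioxolan-2-yl)phenyl]-2-[3,4-bis(benzyloxy)phenyl]-4H-chromen-4-one
Product: 16 3,4-bis(benzyloxy)-2-{5,7-bis(benzyloxy)-2-[3,4-bis(benzyloxy)phenyl]-4-oxo-4H-chromen-8-yl}benzaldehyde
Conditions: 1 M HCl, THF, rt
Reagents that add atoms: water, O
Why: Acid-catalysed acetal hydrolysis is safe at this point because the former phenol oxygen is locked in ring C and cannot form a lactol, and dilute acid at room temperature spares the benzyl ethers and the flavone.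

Step 11
Reactants: 17 2',4',6'-trihydroxyacetophenone
Product: 18 1-[2,4-bis(benzyloxy)-6-hydroxyphenyl]ethanone
Conditions: BnBr (2.1 equiv), K2CO3 (2.2 equiv), DMF, rt to 50 °C
Reagents that add atoms: benzyl bromide, BrCc1ccccc1
Why: Selective Williamson etherification stops at the dibenzyl stage because the last hydroxyl is tied to the acetyl carbonyl by a strong hydrogen bond and is the least nucleophilic.

Step 12
Reactants: 16 3,4-bis(benzyloxy)-2-{5,7-bis(benzyloxy)-2-[3,4-bis(benzyloxy)phenyl]-4-oxo-4H-chromen-8-yl}benzaldehyde; 18 1-[2,4-bis(benzyloxy)-6-hydroxyphenyl]ethanone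
Product: 19 (E)-2'-hydroxy-4',6'-bis(benzyloxy)chalcone whose ring B carries 3,4-bis(benzyloxy) groups and the tetrabenzyl-luteolin-8-yl group at C2
Conditions: KOH (50 % aq., 10 equiv), EtOH/THF, rt; cold 1 M HCl to pH 5
Reagents that add atoms: none
Why: In this Claisen–Schmidt condensation 16 cannot enolise, the enolate of 18 adds and E1cB dehydration gives the E-enone, which stays open in strong base as its phenoxide, and any transient hydroxide opening of the flavone can only reclose through the original O1 because O5 is benzylated.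

Step 13
Reactants: 19 (E)-2'-hydroxychalcone
Product: 20 (2S)-5,7-bis(benzyloxy)-2-{3,4-bis(benzyloxy)-2-[5,7-bis(benzyloxy)-2-(3,4-bis(benzyloxy)phenyl)-4-oxo-4H-chromen-8-yl]phenyl}chroman-4-one
Conditions: quinidine- or quinine-derived 1-[3,5-bis(trifluoromethyl)phenyl]-3-(6'-methoxy-9-epi-cinchonan-9-yl)thiourea (20 mol %, used as whichever pseudoenantiomer delivers the drawn configuration), toluene/CH2Cl2, 0 °C to rt; filtration through silica to remove the base
Reagents that add atoms: none
Why: In this bifunctional cinchona-thiourea-catalysed intramolecular oxa-Michael addition of a 2'-hydroxychalcone (6-endo-trig) the thiourea binds the enone carbonyl and the quinuclidine nitrogen activates the phenol, so with the appropriate pseudoenantiomer oxygen is delivered to the Si face of Cβ and C2 is set as S under catalyst control; a pilot run read out by circular dichroism fixes which member of the pair is used.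

Step 14
Reactants: 20 octabenzyl (2S)-flavanone–flavone
Product: 21 8-{6-[(2S)-5,7-dihydroxy-4-oxochroman-2-yl]-2,3-dihydroxyphenyl}-2-(3,4-dihydroxyphenyl)-5,7-dihydroxy-4H-chromen-4-one (CNP0265600.1)
Conditions: H2 (1 atm), Pd/C (10 wt %), THF/MeOH, rt, stopped when uptake ends
Reagents that add atoms: none
Why: Catalytic hydrogenolysis removes all eight O-benzyl groups under neutral conditions, so no acid or base is present to open the flavanone by retro-oxa-Michael reaction and scramble C2, and the flavone C2=C3 bond and the C2–O1 bond react much more slowly at one atmosphere.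

Compound list
1 | 2-bromo-3-hydroxy-4-methoxybenzaldehyde | COc1ccc(C=O)c(Br)c1O | starting material
2 | 2-bromo-3,4-dihydroxybenzaldehyde | O=Cc1ccc(O)c(O)c1Br | intermediate
3 | 3,4-bis(benzyloxy)-2-bromobenzaldehyde | O=Cc1ccc(OCc2ccccc2)c(OCc2ccccc2)c1Br | intermediate
4 | 2-[3,4-bis(benzyloxy)-2-bromophenyl]-1,3-dioxolane | Brc1c(C2OCCO2)ccc(OCc2ccccc2)c1OCc1ccccc1 | intermediate
5 | [2,3-bis(benzyloxy)-6-(1,3-dioxolan-2-yl)phenyl]lithium | [Li]c1c(C2OCCO2)ccc(OCc2ccccc2)c1OCc1ccccc1 | intermediate
6 | 2-[2,3-bis(benzyloxy)-6-(1,3-dioxolan-2-yl)phenyl]-4,4,5,5-tetramethyl-1,3,2-dioxaborolane | CC1(C)OB(OC1(C)C)c1c(C2OCCO2)ccc(OCc2ccccc2)c1OCc1ccccc1 | intermediate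
7 | 3,5-bis(benzyloxy)phenol | Oc1cc(OCc2ccccc2)cc(OCc2ccccc2)c1 | starting material
8 | 3,5-bis(benzyloxy)-2-iodophenol | Oc1cc(OCc2ccccc2)cc(OCc2ccccc2)c1I | intermediate
9 | 2-[2,3-bis(benzyloxy)-6-(1,3-dioxolan-2-yl)phenyl]-3,5-bis(benzyloxy)phenol | Oc1cc(OCc2ccccc2)cc(OCc2ccccc2)c1-c1c(C2OCCO2)ccc(OCc2ccccc2)c1OCc1ccccc1 | intermediate
10 | 2-[2,3-bis(benzyloxy)-6-(1,3-dioxolan-2-yl)phenyl]-3,5-bis(benzyloxy)-6-iodophenol | Oc1c(I)c(OCc2ccccc2)cc(OCc2ccccc2)c1-c1c(C2OCCO2)ccc(OCc2ccccc2)c1OCc1ccccc1 | intermediate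
11 | 3,4-bis(benzyloxy)benzaldehyde | O=Cc1ccc(OCc2ccccc2)c(OCc2ccccc2)c1 | starting material
12 | 1,2-bis(benzyloxy)-4-ethynylbenzene | C#Cc1ccc(OCc2ccccc2)c(OCc2ccccc2)c1 | intermediate
13 | 1-{3-[2,3-bis(benzyloxy)-6-(1,3-dioxolan-2-yl)phenyl]-4,6-bis(benzyloxy)-2-hydroxyphenyl}-3-[3,4-bis(benzyloxy)phenyl]prop-2-yn-1-one | Oc1c(C(=O)C#Cc2ccc(OCc3ccccc3)c(OCc3ccccc3)c2)c(OCc2ccccc2)cc(OCc2ccccc2)c1-c1c(C2OCCO2)ccc(OCc2ccccc2)c1OCc1ccccc1 | intermediate
14 | (E)-3-(diethylamino) enone formed from 13 by addition of Et2NH (geometry of no consequence) | Oc1c(C(=O)/C=C(/N(CC)CC)c2ccc(OCc3ccccc3)c(OCc3ccccc3)c2)c(OCc2ccccc2)cc(OCc2ccccc2)c1-c1c(C2OCCO2)ccc(OCc2ccccc2)c1OCc1ccccc1 | intermediate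
15 | 5,7-bis(benzyloxy)-8-[2,3-bis(benzyloxy)-6-(1,3-dioxolan-2-yl)phenyl]-2-[3,4-bis(benzyloxy)phenyl]-4H-chromen-4-one | O=c1cc(-c2ccc(OCc3ccccc3)c(OCc3ccccc3)c2)oc2c(-c3c(C4OCCO4)ccc(OCc4ccccc4)c3OCc3ccccc3)c(OCc3ccccc3)cc(OCc3ccccc3)c12 | intermediate
16 | 3,4-bis(benzyloxy)-2-{5,7-bis(benzyloxy)-2-[3,4-bis(benzyloxy)phenyl]-4-oxo-4H-chromen-8-yl}benzaldehyde | O=Cc1ccc(OCc2ccccc2)c(OCc2ccccc2)c1-c1c(OCc2ccccc2)cc(OCc2ccccc2)c2c(=O)cc(-c3ccc(OCc4ccccc4)c(OCc4ccccc4)c3)oc12 | intermediate
17 | 2',4',6'-trihydroxyacetophenone | CC(=O)c1c(O)cc(O)cc1O | starting material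
18 | 1-[2,4-bis(benzyloxy)-6-hydroxyphenyl]ethanone | CC(=O)c1c(O)cc(OCc2ccccc2)cc1OCc1ccccc1 | intermediate
19 | (E)-1-[2,4-bis(benzyloxy)-6-hydroxyphenyl]-3-{3,4-bis(benzyloxy)-2-[5,7-bis(benzyloxy)-2-(3,4-bis(benzyloxy)phenyl)-4-oxo-4H-chromen-8-yl]phenyl}prop-2-en-1-one | O=C(/C=C/c1ccc(OCc2ccccc2)c(OCc2ccccc2)c1-c1c(OCc2ccccc2)cc(OCc2ccccc2)c2c(=O)cc(-c3ccc(OCc4ccccc4)c(OCc4ccccc4)c3)oc12)c1c(O)cc(OCc2ccccc2)cc1OCc1ccccc1 | intermediate
20 | (2S)-octabenzyl ether of the target | O=C1C[C@@H](c2ccc(OCc3ccccc3)c(OCc3ccccc3)c2-c2c(OCc3ccccc3)cc(OCc3ccccc3)c3c(=O)cc(-c4ccc(OCc5ccccc5)c(OCc5ccccc5)c4)oc23)Oc2cc(OCc3ccccc3)cc(OCc3ccccc3)c21 | intermediate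
21 | 8-{6-[(2S)-5,7-dihydroxy-4-oxochroman-2-yl]-2,3-dihydroxyphenyl}-2-(3,4-dihydroxyphenyl)-5,7-dihydroxy-4H-chromen-4-one | O=C1C[C@@H](c2ccc(O)c(O)c2-c2c(O)cc(O)c3c(=O)cc(-c4ccc(O)c(O)c4)oc23)Oc2cc(O)cc(O)c21 | target

Total step count: 14. Longest linear sequence: 11 steps (1, 2, 3, 4, 6, 7, 9, 10, 12, 13, 14).

Steps most likely to fail

1. **Step 9.**
   - *Risk:* The carbon–iodine bond is flanked on both sides and sits on a very electron-rich ring. Oxidative addition and CO uptake may therefore lag behind hydrodeiodination, direct alkynylation followed by benzofuran closure, or capture of the acylpalladium species by diethylamine.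
   - *Fallback (from 10 and 12, back at 15):* The carbonyl carbon is brought in on the alkyne partner instead of as a gas.
     - Alkyne 12 is deprotonated with n-BuLi (THF, −78 °C) to lithium acetylide F1.
     - F1 is acylated with N-methoxy-N-methylcarbamoyl chloride to give propiolic Weinreb amide F2.
     - Iodophenol 10 is treated with iPrMgCl·LiCl (2.2 equiv, THF, −20 °C). The first equivalent removes the phenol proton and the second performs iodine–magnesium exchange, giving dimagnesiated phenoxide F3.
     - F3 is acylated by F2, and the quench delivers ynone 13, which is isolated here.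
     - Warming 13 with Et2NH in EtOH/THF gives 15 through 14.

2. **Step 13.**
   - *Risk:* A plain chalcone offers the catalyst only loose two-point binding, so facial discrimination may be poor. The basic catalyst can also reopen the product and erode the enantiomeric purity with time. In addition, the racemic biaryl axis next to the reacting carbon may create matched and mismatched substrate–catalyst pairs.
   - *Fallback (from 19, back at 20):* Chalcone 19 is closed without stereocontrol (NaOAc, EtOH/THF, reflux) to racemic flavanone F4.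
     - F4 is resolved kinetically by Noyori-type asymmetric transfer hydrogenation (Cp*RhCl[(R,R)-TsDPEN], HCO2H/Et3N, EtOAc, rt, halted near half conversion).
     - This catalyst forms 4R carbinols, and it does so quickly only on the 2R enantiomer, where the 2,4-cis alcohol results.
     - The (2R,4R)-flavan-4-ol F5 is removed by chromatography and unreacted 20 is kept.
     - The flavone carbonyl is a vinylogous ester and should not be reduced.

3. **Step 6.**
   - *Risk:* Transmetalation between two doubly flanked partners may be so slow that protodeboronation of 6 and hydrodeiodination of 8 consume both. The phenoxide may further slow oxidative addition.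
   - *Fallback (from 8 and 4, back at 9):* The coupling is moved to the organozinc manifold with a masked phenol.
     - Phenol 8 is silylated (TBSCl, imidazole, DMF) to silyl ether F6.
     - Bromide 4 is lithiated as in step 4 to 5 and transmetalated with ZnCl2 to arylzinc chloride F7.
     - Negishi coupling of F6 and F7 (Pd2(dba)3, RuPhos, THF, 70 °C) gives silyl-protected biaryl F8.
     - TBAF (THF, 0 °C) releases 9 without touching the acetal.

Further compounds
F1 | step 9 | lithium [3,4-bis(benzyloxy)phenyl]acetylide | [Li]C#Cc1ccc(OCc2ccccc2)c(OCc2ccccc2)c1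
F2 | step 9 | 3-[3,4-bis(benzyloxy)phenyl]-N-methoxy-N-methylprop-2-ynamide | CON(C)C(=O)C#Cc1ccc(OCc2ccccc2)c(OCc2ccccc2)c1
F3 | step 9 | chloromagnesium 2-[2,3-bis(benzyloxy)-6-(1,3-dioxolan-2-yl)phenyl]-3,5-bis(benzyloxy)-6-(chloromagnesio)phenoxide | Cl[Mg]Oc1c([Mg]Cl)c(OCc2ccccc2)cc(OCc2ccccc2)c1-c1c(C2OCCO2)ccc(OCc2ccccc2)c1OCc1ccccc1
F4 | step 13 | racemic octabenzyl flavanone–flavone | O=C1CC(c2ccc(OCc3ccccc3)c(OCc3ccccc3)c2-c2c(OCc3ccccc3)cc(OCc3ccccc3)c3c(=O)cc(-c4ccc(OCc5ccccc5)c(OCc5ccccc5)c4)oc23)Oc2cc(OCc3ccccc3)cc(OCc3ccccc3)c21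
F5 | step 13 | (2R,4R)-cis-flavan-4-ol of the octabenzyl series | O[C@@H]1C[C@H](c2ccc(OCc3ccccc3)c(OCc3ccccc3)c2-c2c(OCc3ccccc3)cc(OCc3ccccc3)c3c(=O)cc(-c4ccc(OCc5ccccc5)c(OCc5ccccc5)c4)oc23)Oc2cc(OCc3ccccc3)cc(OCc3ccccc3)c21
F6 | step 6 | [3,5-bis(benzyloxy)-2-iodophenoxy](tert-butyl)dimethylsilane | C[Si](C)(Oc1cc(OCc2ccccc2)cc(OCc2ccccc2)c1I)C(C)(C)C
F7 | step 6 | [2,3-bis(benzyloxy)-6-(1,3-dioxolan-2-yl)phenyl]zinc chloride | Cl[Zn]c1c(C2OCCO2)ccc(OCc2ccccc2)c1OCc1ccccc1
F8 | step 6 | tert-butyldimethylsilyl ether of 9 | C[Si](C)(Oc1cc(OCc2ccccc2)cc(OCc2ccccc2)c1-c1c(C2OCCO2)ccc(OCc2ccccc2)c1OCc1ccccc1)C(C)(C)C
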